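**Assumptions (one line each)**
- The SMILES is read as the (2S)-flavanone carrying a (2R)-5-hydroxy-5-methyl-2-(prop-1-en-2-yl)hexyl chain at C8 (kurarinol); this chain maps onto (S)-lavandulol, which is not assumed purchasable as a single enantiomer and is therefore made.
- Common reagents that add atoms (MOMCl, I2, mCPBA, etc.) are given with SMILES in each step and are not numbered.
- The route is a paper design; none of it has been run, and the facial sense in step 15 is predicted by analogy, not from a confirmed example.

**Retrosynthetic overview**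
1. Target ⇒ tris-MOM flavanone 20 (global deprotection) ⇒ chromone 16 + arylboronic acid 19; a Rh-catalysed asymmetric 1,4-addition sets C2 and brings in the B ring.
2. Chromone 16 ⇒ 2'-hydroxyacetophenone 15 (DMF-DMA annulation). The pyranone is the only ring built; both benzene rings are purchased. The acetyl comes from directed ortho-metalation of the symmetric arene 13.
3. Tertiary alcohol of 13 ⇒ prenyl alkene of lavandulyl arene 11 (chemoselective epoxidation, then hydride opening).
4. 11 ⇒ aryl iodide 10 (DoM of 5-methoxyresorcinol bis-MOM ether) + (S)-lavandulyl iodide 7 (sp3–sp2 Negishi).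
5. 7 ⇒ Evans dienolate α-prenylation of N-senecioyl oxazolidinone 3, which sets the side-chain stereocentre.

**Route**

Step 1
Reactants: 1 (S)-4-benzyloxazolidin-2-one; 2 3-methylbut-2-enoyl chloride
Product: 3 (S)-4-benzyl-3-(3-methylbut-2-enoyl)oxazolidin-2-one
Conditions: n-BuLi, THF, −78 °C; then 2, −78 → 0 °C
Reagents that add atoms: none beyond the listed reactants
Why: Standard N-acylation of the lithiated Evans auxiliary by the acid chloride.

Step 2
Reactants: 3; 4 prenyl bromide (1-bromo-3-methylbut-2-ene)
Product: 5 (S)-4-benzyl-3-[(2S)-5-methyl-2-(prop-1-en-2-yl)hex-4-enoyl]oxazolidin-2-one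
Conditions: NaHMDS (1.1 equiv), THF, −78 °C; 4 (3 equiv), −78 → −40 °C; minor diastereomer removed by chromatography
Reagents that add atoms: none beyond the listed reactants
Why: Evans deconjugative alkylation: γ-deprotonation gives the chelated Z-dienolate, which is prenylated at Cα on the face opposite the benzyl group, creating the isopropenyl group and the (S)-α-centre (same facial sense as the classic propionimide alkylation).

Step 3
Reactants: 5
Product: 6 (S)-lavandulol [(2S)-5-methyl-2-(prop-1-en-2-yl)hex-4-en-1-ol]
Conditions: LiBH4, MeOH (1 equiv), Et2O, 0 °C (auxiliary 1 recovered)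
Reagents that add atoms: none
Why: Reductive removal of the auxiliary; non-basic hydride conditions avoid epimerisation or conjugation of the β,γ-unsaturated α-centre.

Step 4
Reactants: 6
Product: 7 (S)-lavandulyl iodide [(3S)-3-(iodomethyl)-2,6-dimethylhepta-1,5-diene]
Conditions: I2, PPh3, imidazole, CH2Cl2, 0 °C → rt
Reagents that add atoms: iodine, II
Why: Appel-type iodination of the primary alcohol; the stereocentre is not involved.

Step 5
Reactants: 8 5-methoxyresorcinol
Product: 9 1-methoxy-3,5-bis(methoxymethoxy)benzene
Conditions: MOMCl, i-Pr2NEt, CH2Cl2, 0 °C → rt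
Reagents that add atoms: chloromethyl methyl ether, COCCl
Why: Bis-O-alkylation; MOM serves as both protecting group and ortho-directing group.

Step 6
Reactants: 9
Product: 10 2-iodo-5-methoxy-1,3-bis(methoxymethoxy)benzene
Conditions: n-BuLi, THF, 0 °C, 1 h; I2, −78 °C → rt
Reagents that add atoms: iodine, II
Why: Directed ortho-metalation occurs at the position flanked by two OMOM groups; iodine quench gives a symmetric iodide, so no regiochemical ambiguity arises later.

Step 7
Reactants: 7; 10
Product: 11 5-methoxy-1,3-bis(methoxymethoxy)-2-[(2R)-5-methyl-2-(prop-1-en-2-yl)hex-4-en-1-yl]benzene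
Conditions: 7, t-BuLi (2.1 equiv), Et2O, −78 °C; ZnCl2 (THF), → rt; then 10, Pd(OAc)2 (3 mol %), SPhos (6 mol %), THF, 50 °C
Reagents that add atoms: none
Why: Negishi sp3–sp2 coupling; polar I/Li exchange then Zn transmetalation avoids radical rearrangement of the homoallyl unit, SPhos handles the di-ortho-substituted iodide, and the stereocentre (β to zinc) is untouched; the descriptor becomes R only through CIP priority change.

Step 8
Reactants: 11
Product: 12 2-{(2S)-2-[(3,3-dimethyloxiran-2-yl)methyl]-3-methylbut-3-en-1-yl}-5-methoxy-1,3-bis(methoxymethoxy)benzene (about 1:1 at the oxirane CH; side-chain centre spatially unchanged)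
Conditions: mCPBA (1.05 equiv), NaHCO3, CH2Cl2, −20 → 0 °C
Reagents that add atoms: mCPBA, O=C(OO)c1cccc(Cl)c1
Why: Prilezhaev epoxidation is faster on the trisubstituted prenyl alkene than on the 1,1-disubstituted isopropenyl alkene; the new oxirane centre is erased in step 9.

Step 9
Reactants: 12
Product: 13 (5R)-6-[4-methoxy-2,6-bis(methoxymethoxy)phenyl]-2-methyl-5-(prop-1-en-2-yl)hexan-2-ol
Conditions: LiEt3BH, THF, 0 °C → rt; NaOH/H2O2 work-up
Reagents that add atoms: none
Why: Super-Hydride opens the epoxide by SN2 at the less substituted carbon, giving the tertiary alcohol (net Markovnikov hydration of the prenyl group only).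

Step 10
Reactants: 13
Product: 14 1-{3-[(2R)-5-hydroxy-5-methyl-2-(prop-1-en-2-yl)hexyl]-6-methoxy-2,4-bis(methoxymethoxy)phenyl}ethan-1-one
Conditions: n-BuLi (2.5 equiv), TMEDA, THF, −20 → 0 °C; MeC(O)N(OMe)Me (4 equiv), −78 °C → rt
Reagents that add atoms: N-methoxy-N-methylacetamide, CC(=O)N(C)OC
Why: After O-deprotonation, a second DoM occurs at the only ring C–H, flanked by OMOM and OMe (both such positions are equivalent by symmetry), and Weinreb acylation gives the methyl ketone without over-addition.

Step 11
Reactants: 14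
Product: 15 1-{2-hydroxy-3-[(2R)-5-hydroxy-5-methyl-2-(prop-1-en-2-yl)hexyl]-6-methoxy-4-(methoxymethoxy)phenyl}ethan-1-one
Conditions: conc. HCl (2 equiv), MeOH, 0 °C → rt, stopped at mono-deprotection
Reagents that add atoms: none
Why: Chelation-assisted acetal cleavage removes the MOM ortho to the carbonyl much faster than the para MOM; the tertiary alcohol and alkene tolerate the dilute acid.

Step 12
Reactants: 15
Product: 16 8-[(2R)-5-hydroxy-5-methyl-2-(prop-1-en-2-yl)hexyl]-5-methoxy-7-(methoxymethoxy)-4H-chromen-4-one
Conditions: DMF-DMA, toluene, 95 °C; concentrate; AcOH, 60 °C (enaminone not isolated)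
Reagents that add atoms: DMF dimethyl acetal, COC(OC)N(C)C (supplies C2)
Why: Enaminone formation at the acetyl methyl, then acid-promoted 6-endo addition of the phenol and loss of Me2NH, closes the pyranone ring (standard chromone annulation) while the 7-OMOM is retained.

Step 13
Reactants: 17 4-bromoresorcinol
Product: 18 1-bromo-2,4-bis(methoxymethoxy)benzene
Conditions: MOMCl, i-Pr2NEt, CH2Cl2, 0 °C → rt
Reagents that add atoms: chloromethyl methyl ether, COCCl
Why: Simple bis-O-alkylation.

Step 14
Reactants: 18
Product: 19 [2,4-bis(methoxymethoxy)phenyl]boronic acid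
Conditions: n-BuLi, THF, −78 °C; B(Oi-Pr)3; aq. NH4Cl
Reagents that add atoms: triisopropyl borate, CC(C)OB(OC(C)C)OC(C)C; water, O
Why: Br/Li exchange, borate trapping and mild hydrolysis; MOM groups survive the near-neutral work-up.

Step 15
Reactants: 16; 19 (4 equiv, added in portions)
Product: 20 (2S)-2-[2,4-bis(methoxymethoxy)phenyl]-8-[(2R)-5-hydroxy-5-methyl-2-(prop-1-en-2-yl)hexyl]-5-methoxy-7-(methoxymethoxy)-2,3-dihydro-4H-chromen-4-one
Conditions: [Rh(OH)(cod)]2 (3 mol %), (S)-MeO-F12-BIPHEP (7 mol %), toluene/H2O 10:1, 30 °C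
Reagents that add atoms: none beyond the listed reactants (water supplies only H-3)
Why: Hayashi–Miyaura asymmetric 1,4-addition to the chromone; the electron-poor bisphosphine speeds insertion and suppresses 1,2-addition and ring opening, and the ligand alone controls C2. The (S)-ligand is predicted to give 2S by analogy with cyclohexenone; this must be confirmed by CD on the first run, and the (R)-ligand used if the sense is reversed.

Step 16
Reactants: 20
Product: 21 target, (2S)-2-(2,4-dihydroxyphenyl)-7-hydroxy-8-[(2R)-5-hydroxy-5-methyl-2-(prop-1-en-2-yl)hexyl]-5-methoxy-2,3-dihydro-4H-chromen-4-one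
Conditions: 3 M aq. HCl/MeOH (1:4), 40 °C, monitored
Reagents that add atoms: none
Why: Acidic acetal hydrolysis removes all three aryl MOM ethers; base is avoided, so C2 cannot epimerise through the chalcone, and the side-chain centre has no epimerisation pathway.

**Compound list**
1 | (S)-4-benzyloxazolidin-2-one | O=C1N[C@@H](Cc2ccccc2)CO1 | starting material
2 | 3-methylbut-2-enoyl chloride | CC(C)=CC(Cl)=O | starting material
3 | (S)-4-benzyl-3-(3-methylbut-2-enoyl)oxazolidin-2-one | CC(C)=CC(=O)N1[C@@H](Cc2ccccc2)COC1=O | intermediate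
4 | prenyl bromide | CC(C)=CCBr | starting material
5 | (S)-4-benzyl-3-[(2S)-5-methyl-2-(prop-1-en-2-yl)hex-4-enoyl]oxazolidin-2-one | C=C(C)[C@H](CC=C(C)C)C(=O)N1[C@@H](Cc2ccccc2)COC1=O | intermediate
6 | (S)-lavandulol | C=C(C)[C@H](CC=C(C)C)CO | intermediate
7 | (S)-lavandulyl iodide | C=C(C)[C@H](CC=C(C)C)CI | intermediate
8 | 5-methoxyresorcinol | COc1cc(O)cc(O)c1 | starting material
9 | 1-methoxy-3,5-bis(methoxymethoxy)benzene | COCOc1cc(OC)cc(OCOC)c1 | intermediate
10 | 2-iodo-5-methoxy-1,3-bis(methoxymethoxy)benzene | COCOc1cc(OC)cc(OCOC)c1I | intermediate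
11 | (R)-lavandulyl arene | C=C(C)[C@H](CC=C(C)C)Cc1c(OCOC)cc(OC)cc1OCOC | intermediate
12 | epoxide (mixture at oxirane CH) | C=C(C)[C@H](CC1OC1(C)C)Cc1c(OCOC)cc(OC)cc1OCOC | intermediate
13 | (5R)-6-[4-methoxy-2,6-bis(methoxymethoxy)phenyl]-2-methyl-5-(prop-1-en-2-yl)hexan-2-ol | C=C(C)[C@H](CCC(C)(C)O)Cc1c(OCOC)cc(OC)cc1OCOC | intermediate
14 | bis-MOM acetophenone | C=C(C)[C@H](CCC(C)(C)O)Cc1c(OCOC)cc(OC)c(C(C)=O)c1OCOC | intermediate
15 | 2'-hydroxy-4'-MOM acetophenone | C=C(C)[C@H](CCC(C)(C)O)Cc1c(OCOC)cc(OC)c(C(C)=O)c1O | intermediate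
16 | 8-alkyl-5-methoxy-7-(methoxymethoxy)chromone | C=C(C)[C@H](CCC(C)(C)O)Cc1c(OCOC)cc(OC)c2c1OC=CC2=O | intermediate
17 | 4-bromoresorcinol | Oc1ccc(Br)c(O)c1 | starting material
18 | 1-bromo-2,4-bis(methoxymethoxy)benzene | COCOc1ccc(Br)c(OCOC)c1 | intermediate
19 | [2,4-bis(methoxymethoxy)phenyl]boronic acid | COCOc1ccc(B(O)O)c(OCOC)c1 | intermediate
20 | tris-MOM (2S)-flavanone | C=C(C)[C@H](CCC(C)(C)O)Cc1c(OCOC)cc(OC)c2c1O[C@H](c1ccc(OCOC)cc1OCOC)CC2=O | intermediate
21 | CID44563198 (kurarinol) | C=C(C)[C@H](CCC(C)(C)O)Cc1c(O)cc(OC)c2c1O[C@H](c1ccc(O)cc1O)CC2=O | target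

**Count**
Total steps: 16. Longest linear sequence: 12 (steps 1–4, 7–12, 15, 16).

**Three steps most likely to fail, with fallbacks**
1. Step 15 (ortho-alkoxy arylboronic acid adding to an electron-rich, 8-substituted chromone; yield and ee uncertain). Fallback: Claisen–Schmidt condensation of 15 with 2,4-bis(methoxymethoxy)benzaldehyde to the chalcone, then oxa-Michael cyclisation (NaOAc or a cinchona-thiourea catalyst). The C2 epimers are diastereomers because of the side-chain centre, so they can be separated by chromatography or HPLC and the wrong one recycled by base equilibration.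
2. Step 7 (Negishi coupling of a β-branched homoallylic zinc with a di-ortho-alkoxy aryl iodide). Fallback: reverse the polarity. Alkylate the dienolate of the (R)-auxiliary senecioyl imide with 2,6-bis(methoxymethoxy)-4-methoxybenzyl bromide (from 9 by DoM/DMF, NaBH4, MsCl/LiBr). Then LiBH4, I2/PPh3, and Cu-catalysed opening of isobutylene oxide by the derived organometallic install CH2C(Me)2OH directly, which also replaces steps 8–9.
3. Step 16 (acid deprotection in the presence of the tertiary alcohol, the isopropenyl group next to a free 7-OH, and an electron-rich benzylic C2–O bond). Fallback: change the protecting-group plan. Remove both MOMs at the acetophenone stage, form the chromone, silylate 7-OH (TBS), couple with 2,4-bis(TBSO)phenylboronic acid pinacol ester, and finish with buffered fluoride (TBAF/AcOH or HF·pyridine).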